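**Retrosynthetic overview**
1. Target 8 ⇒ rhamnetin 3,5-disulfate 7 by a last O-sulfation at the more acidic 4'-OH; 7 ⇒ ketal 6 by hydrogenolysis in the same flask.
2. 6 ⇒ 5 by forced double O-sulfation of 3-OH and the chelated 5-OH while the catechol is tied up.
3. 5 ⇒ rhamnetin 4 + Ph2CCl2: two C–O bonds, a temporary 1,3-dioxole on ring B.
4. 4 ⇒ quercetin 1 + Me2SO4: the key C–O bond (O7–CH3) by boron-templated, site-selective methylation of unprotected quercetin.
5. Rings A, C and B are bought intact with quercetin; the only ring made (and later removed) is the dioxole of step 2; no C–C bond is formed.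

Assumption: the target has no stereocentre, so no stereocontrol is needed; sulfate half-esters are written as neutral hydrogen sulfates as in the target SMILES, are handled as triethylammonium, tetrabutylammonium or potassium salts, and the free acid is released by H+-form cation exchange at 0 °C just before use.

**Step 1**
Reactants: 1 quercetin (3,5,7,3',4'-pentahydroxyflavone)
Product: 4 rhamnetin (3,5,3',4'-tetrahydroxy-7-methoxyflavone), via quercetin 3',4'-cyclic borate 2 (not isolated), via rhamnetin 3',4'-cyclic borate 3 (not isolated)
Conditions: B(OH)3 (4 equiv), NaOH (pH-stat 9.3), H2O/acetone 3:1, Ar, 20 °C; Me2SO4 (1.25 equiv, slow addition); then HCl to pH 2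
Reagents that add atoms: dimethyl sulfate COS(=O)(=O)OC; boric acid OB(O)O (its boron stays only in 2 and 3)
Why: Proposed new method: boron-templated site-selective Williamson O-methylation of an unprotected pentahydroxyflavonol, in which borate at pH 9.3 locks the 3',4'-catechol as a cyclic borate ester (shielding the otherwise most reactive 4'-O) and can also engage the 3-hydroxy-4-oxo chelate, the 3-OH and 5-OH stay hydrogen-bonded to the carbonyl and un-ionised, and the only free phenoxide, the most acidic 7-O−, attacks dimethyl sulfate by SN2 to form the O7–CH3 bond; the closest known reaction type is partial alkylation of catechol-bearing phenols under borate masking, which has not been used to single out O-7 of a flavonol with a free 3-OH.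

**Step 2**
Reactants: 4 rhamnetin
Product: 5 3',4'-O-diphenylmethylenerhamnetin (3,5-dihydroxy-7-methoxy-2-(2,2-diphenyl-1,3-benzodioxol-5-yl)chromen-4-one)
Conditions: Ph2CCl2 (1.5 equiv), Ph2O, 175 °C, 30 min
Reagents that add atoms: dichlorodiphenylmethane ClC(Cl)(c1ccccc1)c1ccccc1
Why: Catechol ketalization (double O-alkylation by the gem-dichloride through a diphenyl-stabilised oxocarbenium ion) closes the five-membered dioxole only at the ortho-diphenol, since 3-OH and 5-OH have no partner oxygen in reach and revert on work-up.

**Step 3**
Reactants: 5 3',4'-O-diphenylmethylenerhamnetin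
Product: 6 3',4'-O-diphenylmethylenerhamnetin 3,5-bis(hydrogen sulfate)
Conditions: Me3N·SO3 (12 equiv), Et3N, MeCN, microwave, 100 °C, 45 min; isolated as the bis(triethylammonium) salt (Sephadex LH-20)
Reagents that add atoms: sulfur trioxide–trimethylamine complex C[N+](C)(C)S(=O)(=O)[O-]
Why: O-sulfation by sulfur trioxide transfer from the amine complex to the phenoxides, pushed with excess reagent and microwave heating as in per-sulfation of polyphenols, also takes the hydrogen-bonded 5-OH, and the basic medium leaves ketal, methyl ether and pyranone intact.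

**Step 4**
Reactants: 6 3',4'-O-diphenylmethylenerhamnetin 3,5-bis(hydrogen sulfate)
Product: 8 rhamnetin 3,5,4'-tris(hydrogen sulfate) (target), via rhamnetin 3,5-disulfate 7 (not isolated)
Conditions: H2 (1 atm), Pd(OH)2 on carbon, DMF, 20 °C; N2 purge; then Bu4NHSO4 (1.5 equiv), DCC (5 equiv), DMF/pyridine, 4 °C, 24 h; KOAc, MeOH (tripotassium salt)
Reagents that add atoms: tetrabutylammonium hydrogen sulfate CCCC[N+](CCCC)(CCCC)CCCC.OS(=O)(=O)[O-]
Why: Hydrogenolysis of the doubly benzylic ketal C–O bonds frees the catechol without touching aryl sulfates or the chromone, and carbodiimide-mediated sulfation (DCC-activated hydrogen sulfate) then sulfates only the more acidic 4'-OH, which is conjugated to the carbonyl through C-2, while the 3'-OH is less acidic and shielded by the neighbouring sulfate anion.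

**Compound list**
1 | quercetin (3,5,7,3',4'-pentahydroxyflavone) | O=c1c(O)c(-c2ccc(O)c(O)c2)oc2cc(O)cc(O)c12 | starting material
2 | quercetin 3',4'-O-cyclic hydroxyborate (drawn as the neutral B–OH ester; present at pH 9.3 as its hydroxide adduct) | O=c1c(O)c(-c2ccc3OB(O)Oc3c2)oc2cc(O)cc(O)c12 | intermediate (not isolated)
3 | rhamnetin 3',4'-O-cyclic hydroxyborate (7-O-methyl derivative of 2) | COc1cc(O)c2c(=O)c(O)c(-c3ccc4OB(O)Oc4c3)oc2c1 | intermediate (not isolated)
4 | rhamnetin (3,5,3',4'-tetrahydroxy-7-methoxyflavone) | COc1cc(O)c2c(=O)c(O)c(-c3ccc(O)c(O)c3)oc2c1 | intermediate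
5 | 3',4'-O-diphenylmethylenerhamnetin | COc1cc(O)c2c(=O)c(O)c(-c3ccc4c(c3)OC(c5ccccc5)(c6ccccc6)O4)oc2c1 | intermediate
6 | 3',4'-O-diphenylmethylenerhamnetin 3,5-bis(hydrogen sulfate) | COc1cc(OS(=O)(=O)O)c2c(=O)c(OS(=O)(=O)O)c(-c3ccc4c(c3)OC(c5ccccc5)(c6ccccc6)O4)oc2c1 | intermediate
7 | rhamnetin 3,5-bis(hydrogen sulfate) (3',4'-catechol free) | COc1cc(OS(=O)(=O)O)c2c(=O)c(OS(=O)(=O)O)c(-c3ccc(O)c(O)c3)oc2c1 | intermediate (not isolated)
8 | rhamnetin 3,5,4'-tri-O-sulfate (achiral) | COc1cc(OS(=O)(=O)O)c2c(=O)c(OS(=O)(=O)O)c(-c3ccc(OS(=O)(=O)O)c(O)c3)oc2c1 | target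

**Total step count:** 4. **Longest linear sequence:** 4.

**Steps most likely to fail, with fallbacks**

Step 1 (the proposed new method) may give 3-O-methyl or 3,7-di-O-methyl by-products if the 3-OH is not masked well enough, or 4'-O-methylation if the borate ester opens. The fallback sets out from 1 and uses the known order of events: 1 is heated with Ph2CCl2 in Ph2O at 175 °C to give 3',4'-O-diphenylmethylenequercetin F1, whose most acidic free hydroxyl (7-OH) is then methylated with MeI (1.1 equiv) and K2CO3 in DMF at 20 °C. This comes back to the route at 5, so step 2 is no longer needed and the count stays at 4.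

Step 3 may stop at the 3-monosulfate because the 5-OH is chelated to the carbonyl. The fallback sets out from 5 and switches from direct sulfur trioxide transfer to a protected sulfate diester. 2,2,2-Trichloroethyl chlorosulfate with Et3N and DMAP in THF gives 3',4'-O-diphenylmethylenerhamnetin 3,5-bis(2,2,2-trichloroethyl sulfate) F2, a neutral compound that can be purified on silica. Zn dust and HCO2NH4 in MeOH then remove both trichloroethyl groups, and the route is rejoined at 6.

Step 4 may give some 3'-sulfate or 3',4'-disulfate, or the carbodiimide stage may suffer in the hydrogenation mixture. The fallback sets out from 6 and replaces the chemical sulfation by a biocatalytic one. Hydrogenolysis (H2, Pd(OH)2 on carbon, THF/MeOH) is worked up to isolate 7 as its potassium salt. Bacterial aryl sulfotransferase (from Desulfitobacterium hafniense) with potassium 4-nitrophenyl sulfate (KO3SOC6H4NO2) as donor in Tris–glycine buffer at pH 8.9 and 30 °C then sulfates the 4'-OH, the site this enzyme takes in 3-O-substituted quercetins. This comes back to the route at 8; no new compound is made (F0).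

**Further compounds**
F1 | step 1 | 3',4'-O-diphenylmethylenequercetin | O=c1c(O)c(-c2ccc3c(c2)OC(c4ccccc4)(c5ccccc5)O3)oc2cc(O)cc(O)c12
F2 | step 3 | 3',4'-O-diphenylmethylenerhamnetin 3,5-bis(2,2,2-trichloroethyl sulfate) | COc1cc(OS(=O)(=O)OCC(Cl)(Cl)Cl)c2c(=O)c(OS(=O)(=O)OCC(Cl)(Cl)Cl)c(-c3ccc4c(c3)OC(c5ccccc5)(c6ccccc6)O4)oc2c1
F0 | step 4 | none | none
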